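**Retrosynthetic overview**

1. Target 18 ← triol 17 (oxidation of the C17 carbinol only) ← alkynoate 16 (Z enoate by syn methylcupration) ← alkyne triol 15 ← ketone 13 (equatorial hydroxymethylation at C8).
2. Ring B of 13 is not closed by cyclisation. It comes from the five-membered ring of trans-hydrindanone 6, enlarged by one carbon: C9 is added to the C8 carbonyl with the whole butynyl chain as an α-selenoalkyllithium and then takes over the C8–C10 ring bond (11 → 12).
3. Enabling feature: in 11 the tertiary carbinol carbon C8 of the ring C5–C6–C7–C8–C10 carries the exocyclic C9–Se bond, and its ring neighbour C10 is quaternary and so the best migrating group. The carbinol oxygen ends as the C8 ketone that later accepts C17.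
4. 6 ← (R)-Hajos–Parrish ketone 1, which supplies ring A, the C10 stereocentre and the five-membered ring. The C4 methyls, C3–OH and C5–H follow by deconjugative methylation, reduction and hydrogenation.
5. Ring order: ring A and the five-membered ring are present in 1; ring B arises last from the five-membered ring, in step 8.

Key step: step 8

Remark: carbon numbers are the labdane numbers of the target (C3 carbinol, C4 gem-dimethyl, C8 carbinol bearing C17, C9 bearing the chain C11–C16, C10 with the angular methyl); 1 and 7 are taken as commercial.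

**Route**

Step 1
Reactants: 1 (R)-Hajos–Parrish ketone
Product: 2 (7a'R)-7a'-methyl-2',3',7',7a'-tetrahydrospiro[1,3-dioxolane-2,1'-inden]-5'(6'H)-one
Conditions: HOCH2CH2OH, p-TsOH (cat.), 4 Å MS, 20 °C
Reagents that add atoms: ethane-1,2-diol OCCO
Why: Acid-catalysed ketalisation should mask only the saturated, more electrophilic cyclopentanone carbonyl (C8) and leave the vinylogous enone carbonyl, as in the selective monoketalisation of the Wieland–Miescher ketone; no stereocentre is formed.

Step 2
Reactants: 2 the C8 dioxolane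
Product: 3 (7a'R)-4',4',7a'-trimethyl-2',6',7',7a'-tetrahydrospiro[1,3-dioxolane-2,1'-inden]-5'(4'H)-one
Conditions: KOtBu (3 equiv), MeI (6 equiv), t-BuOH/THF, 0 to 20 °C
Reagents that add atoms: iodomethane CI
Why: Deconjugative α,α-dimethylation of the enone: the extended potassium dienolate is alkylated twice at C4 and the double bond ends at C5=C6, as in the Wieland–Miescher ketal and testosterone series; no stereocentre is formed.

Step 3
Reactants: 3 the 4,4-dimethyl β,γ-enone
Product: 4 (5'R,7a'R)-4',4',7a'-trimethyl-2',4',5',6',7',7a'-hexahydrospiro[1,3-dioxolane-2,1'-inden]-5'-ol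
Conditions: NaBH4, MeOH, 0 °C
Reagents that add atoms: none
Why: Borohydride reduction of the neopentyl C3 ketone by axial hydride delivery should give the equatorial alcohol cis to the C10 methyl (3R), the usual outcome for 4,4-dimethyl-3-ketones.

Step 4
Reactants: 4 the homoallylic alcohol
Product: 6 (3aR,5R,7aR)-5-hydroxy-4,4,7a-trimethyloctahydro-1H-inden-1-one, via saturated ketal 5 (not isolated)
Conditions: H2 (5 bar), Pd/C, EtOAc; filter; then 2 M HCl, THF, 20 °C
Reagents that add atoms: water O
Why: Heterogeneous catalytic hydrogenation should add H2 to C5=C6 from the face opposite the C10 methyl and the syn C4 methyl, setting C5–H trans to the angular methyl (trans-hydrindane, as with 14-ene steroids), and acid-catalysed ketal hydrolysis then frees the C8 ketone.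

Step 5
Reactants: 7 5-(trimethylsilyl)pent-4-yn-1-ol
Product: 8 5-(trimethylsilyl)pent-4-ynal
Conditions: TEMPO (0.1 equiv), PhI(OAc)2 (1.1 equiv), CH2Cl2, 20 °C
Reagents that add atoms: none
Why: Oxoammonium (TEMPO) oxidation of a primary alcohol stops at the aldehyde and leaves the silyl alkyne untouched.

Step 6
Reactants: 8 5-(trimethylsilyl)pent-4-ynal
Product: 9 [5,5-bis(phenylselanyl)pent-1-yn-1-yl]trimethylsilane
Conditions: PhSeH (2.1 equiv), ZnCl2 (0.5 equiv), CH2Cl2, 20 °C
Reagents that add atoms: benzeneselenol [SeH]c1ccccc1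
Why: Lewis acid-catalysed selenoacetalisation of an aldehyde is the standard entry to precursors of α-selenoalkyllithiums.

Step 7
Reactants: 9 the selenoacetal; 6 the hydroxy hydrindanone
Product: 11 (1R,3aR,5R,7aR)-4,4,7a-trimethyl-1-[1-(phenylselanyl)-5-(trimethylsilyl)pent-4-yn-1-yl]octahydro-1H-indene-1,5-diol (both epimers at the selenium-bearing carbon), via lithio selenide 10 (not isolated)
Conditions: 9 (2.5 equiv), n-BuLi (2.4 equiv), THF, −78 °C; then 6, −78 °C; aq. NH4Cl
Reagents that add atoms: none
Why: Selenium–lithium exchange gives a weakly basic, strongly nucleophilic α-selenoalkyllithium; after one equivalent is spent on the C3 hydroxyl it should add (1,2-addition) to the neopentyl C8 ketone from the face opposite the angular methyl, as nucleophiles do with 17-keto steroids, while the configuration at the selenium-bearing carbon is uncontrolled and need not be controlled.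

Step 8
Reactants: 11 the β-hydroxy selenide
Product: 12 (4aS,6R,8aR)-6-hydroxy-5,5,8a-trimethyl-1-[4-(trimethylsilyl)but-3-yn-1-yl]octahydronaphthalen-2(1H)-one (C9 epimers)
Conditions: AgBF4 (2 equiv) on neutral Al2O3, CH2Cl2, 0 to 20 °C
Reagents that add atoms: none
Why: Monovalent silver binds the selenium of 11 and, as PhSeAg leaves C9, the C8–C10 ring bond lying antiperiplanar to the C9–Se bond shifts to C9 while the C8 hydroxyl collapses to the ketone. This is the seleno-pinacol (semipinacol) ring enlargement of a 1-(1-selenoalkyl)cycloalkanol, the selenium counterpart of the Tiffeneau–Demjanov ring expansion, a known way from cyclopentanones to 2-alkylcyclohexanones. Ring B (C5–C6–C7–C8–C9–C10) is closed not by cyclisation but by this 1,2-alkyl shift, which inserts C9 between C8 and C10 of the five-membered ring C5–C6–C7–C8–C10. C10 migrates with retention, so the quaternary centre and the trans ring fusion are carried over unchanged, whereas C9 is formed with inversion at the selenium-bearing carbon and therefore as the epimer pair present in 11, which step 9 converges. The step needs migration of C10 and not of the C7 methylene: the fully substituted C10 is the better migrating group in this cationic shift, and the rotamer that places the large selenium anti to the large C10 should be the populated one. The alkyne is silylated to keep silver off a terminal C–H, and it and the free C3 hydroxyl should be spectators.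

Step 9
Reactants: 12 the ring-enlarged ketone (C9 epimers)
Product: 13 (1S,4aS,6R,8aR)-1-(but-3-yn-1-yl)-6-hydroxy-5,5,8a-trimethyloctahydronaphthalen-2(1H)-one
Conditions: NaOMe (0.5 equiv), MeOH, 40 °C
Reagents that add atoms: none
Why: Methoxide-mediated protodesilylation frees the alkyne and base-catalysed enolisation equilibrates C9, where axial reprotonation of the C8–C9 enolate from the face opposite the angular methyl and the thermodynamic preference should both favour the equatorial chain cis to the C10 methyl (9S).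

Step 10
Reactants: 13 the alkynyl ketone
Product: 15 (1S,2R,4aS,6R,8aR)-1-(but-3-yn-1-yl)-2-(hydroxymethyl)-5,5,8a-trimethyldecahydronaphthalene-2,6-diol, via hydroxy silane 14 (not isolated)
Conditions: ClMgCH2SiMe2(OiPr) (5 equiv), THF, 0 to 20 °C; H2O; then H2O2 (30%), KF, KHCO3, THF/MeOH, 20 °C
Reagents that add atoms: (isopropoxydimethylsilyl)methylmagnesium chloride CC(C)O[Si](C)(C)C[Mg]Cl; hydrogen peroxide OO
Why: Nucleophilic hydroxymethylation with the silylmethyl Grignard reagent should occur by equatorial attack on the C8 ketone because the axial path is blocked by the syn-axial C10 methyl, which places C17 trans and the hydroxyl cis to that methyl (8R), and Tamao–Fleming oxidation then turns C–Si into C–OH.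

Step 11
Reactants: 15 the alkyne triol
Product: 16 methyl 5-[(1S,2R,4aS,6R,8aR)-2,6-dihydroxy-2-(hydroxymethyl)-5,5,8a-trimethyldecahydronaphthalen-1-yl]pent-2-ynoate
Conditions: PdCl2 (0.1 equiv), CuCl2 (2.2 equiv), NaOAc (2.2 equiv), CO (1 atm), MeOH, 20 °C
Reagents that add atoms: carbon monoxide [C-]#[O+]; methanol CO
Why: Oxidative methoxycarbonylation of a terminal alkyne, catalysed by divalent palladium with CuCl2 as reoxidant, gives the alkynoate without protection of the hydroxyls.

Step 12
Reactants: 16 the alkynoate triol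
Product: 17 methyl (2Z)-5-[(1S,2R,4aS,6R,8aR)-2,6-dihydroxy-2-(hydroxymethyl)-5,5,8a-trimethyldecahydronaphthalen-1-yl]-3-methylpent-2-enoate
Conditions: Me2CuLi (6 equiv, from CuI and MeLi), THF, −78 °C; MeOH, −78 °C; aq. NH4Cl
Reagents that add atoms: lithium dimethylcuprate [Li+].C[Cu-]C
Why: Syn carbocupration of the alkynoate at −78 °C followed by protonation with retention puts the new methyl cis to hydrogen and the ester cis to the chain, which is the Z enoate, while excess cuprate absorbs the three hydroxyl protons.

Step 13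
Reactants: 17 the Z-enoate triol
Product: 18 methyl (2Z)-5-[(1S,2R,4aS,6R,8aR)-2-formyl-2,6-dihydroxy-5,5,8a-trimethyldecahydronaphthalen-1-yl]-3-methylpent-2-enoate (target)
Conditions: TEMPO (0.1 equiv), NCS (1.3 equiv), Bu4NCl (0.1 equiv), CH2Cl2/aq. NaHCO3–K2CO3 (pH 8.6), 20 °C
Reagents that add atoms: none
Why: Oxoammonium (TEMPO/NCS) oxidation should select the primary C17 carbinol over the hindered secondary C3 hydroxyl and the tertiary one, stop at the aldehyde, and involve no glycol-cleaving oxidant.

**Compound list**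

1 | (R)-Hajos–Parrish ketone, (7aR)-7a-methyl-2,3,7,7a-tetrahydro-1H-indene-1,5(6H)-dione | O=C1[C@]2(C)CCC(=O)C=C2CC1 | starting material
2 | (7a'R)-7a'-methyl-2',3',7',7a'-tetrahydrospiro[1,3-dioxolane-2,1'-inden]-5'(6'H)-one | O1CCOC12[C@]3(C)CCC(=O)C=C3CC2 | intermediate
3 | (7a'R)-4',4',7a'-trimethyl-2',6',7',7a'-tetrahydrospiro[1,3-dioxolane-2,1'-inden]-5'(4'H)-one | O1CCOC12[C@]3(C)CCC(=O)C(C)(C)C3=CC2 | intermediate
4 | (5'R,7a'R)-4',4',7a'-trimethyl-2',4',5',6',7',7a'-hexahydrospiro[1,3-dioxolane-2,1'-inden]-5'-ol | O1CCOC12[C@]3(C)CC[C@@H](O)C(C)(C)C3=CC2 | intermediate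
5 | (3a'R,5'R,7a'R)-4',4',7a'-trimethyloctahydrospiro[1,3-dioxolane-2,1'-inden]-5'-ol | O1CCOC12[C@]3(C)CC[C@@H](O)C(C)(C)[C@H]3CC2 | intermediate
6 | (3aR,5R,7aR)-5-hydroxy-4,4,7a-trimethyloctahydro-1H-inden-1-one | O=C1[C@]2(C)CC[C@@H](O)C(C)(C)[C@H]2CC1 | intermediate
7 | 5-(trimethylsilyl)pent-4-yn-1-ol | C[Si](C)(C)C#CCCCO | starting material
8 | 5-(trimethylsilyl)pent-4-ynal | C[Si](C)(C)C#CCCC=O | intermediate
9 | [5,5-bis(phenylselanyl)pent-1-yn-1-yl]trimethylsilane | C[Si](C)(C)C#CCCC([Se]c1ccccc1)[Se]c1ccccc1 | intermediate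
10 | [5-lithio-5-(phenylselanyl)pent-1-yn-1-yl]trimethylsilane | [Li]C(CCC#C[Si](C)(C)C)[Se]c1ccccc1 | intermediate
11 | (1R,3aR,5R,7aR)-4,4,7a-trimethyl-1-[1-(phenylselanyl)-5-(trimethylsilyl)pent-4-yn-1-yl]octahydro-1H-indene-1,5-diol, both epimers at the selenium-bearing carbon | O[C@@]1(C(CCC#C[Si](C)(C)C)[Se]c3ccccc3)[C@]2(C)CC[C@@H](O)C(C)(C)[C@H]2CC1 | intermediate
12 | (4aS,6R,8aR)-6-hydroxy-5,5,8a-trimethyl-1-[4-(trimethylsilyl)but-3-yn-1-yl]octahydronaphthalen-2(1H)-one, C9 epimers | C[Si](C)(C)C#CCCC1[C@]2(C)CC[C@@H](O)C(C)(C)[C@H]2CCC1=O | intermediate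
13 | (1S,4aS,6R,8aR)-1-(but-3-yn-1-yl)-6-hydroxy-5,5,8a-trimethyloctahydronaphthalen-2(1H)-one | C#CCC[C@H]1[C@]2(C)CC[C@@H](O)C(C)(C)[C@H]2CCC1=O | intermediate
14 | (1S,2R,4aS,6R,8aR)-1-(but-3-yn-1-yl)-2-{[dimethyl(propan-2-yloxy)silyl]methyl}-5,5,8a-trimethyldecahydronaphthalene-2,6-diol | C#CCC[C@H]1[C@]2(C)CC[C@@H](O)C(C)(C)[C@H]2CC[C@]1(O)C[Si](C)(C)OC(C)C | intermediate
15 | (1S,2R,4aS,6R,8aR)-1-(but-3-yn-1-yl)-2-(hydroxymethyl)-5,5,8a-trimethyldecahydronaphthalene-2,6-diol | C#CCC[C@H]1[C@]2(C)CC[C@@H](O)C(C)(C)[C@H]2CC[C@]1(O)CO | intermediate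
16 | methyl 5-[(1S,2R,4aS,6R,8aR)-2,6-dihydroxy-2-(hydroxymethyl)-5,5,8a-trimethyldecahydronaphthalen-1-yl]pent-2-ynoate | COC(=O)C#CCC[C@H]1[C@]2(C)CC[C@@H](O)C(C)(C)[C@H]2CC[C@]1(O)CO | intermediate
17 | methyl (2Z)-5-[(1S,2R,4aS,6R,8aR)-2,6-dihydroxy-2-(hydroxymethyl)-5,5,8a-trimethyldecahydronaphthalen-1-yl]-3-methylpent-2-enoate | COC(=O)/C=C(/C)CC[C@H]1[C@]2(C)CC[C@@H](O)C(C)(C)[C@H]2CC[C@]1(O)CO | intermediate
18 | methyl (2Z)-5-[(1S,2R,4aS,6R,8aR)-2-formyl-2,6-dihydroxy-5,5,8a-trimethyldecahydronaphthalen-1-yl]-3-methylpent-2-enoate | COC(=O)/C=C(/C)CC[C@H]1[C@]2(C)CC[C@@H](O)C(C)(C)[C@H]2CC[C@]1(O)C=O | target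

**Step count and risks**

Total step count: 13. Longest linear sequence: 11 steps (steps 1–4 and 7–13); steps 5–6 make the selenoacetal branch, which joins at step 7.

Steps most likely to fail:

1. Step 8. Ionisation at the secondary selenium-bearing carbon may be slow, so that oxirane closure or loss of selenium and hydroxyl to an olefin outruns the 1,2-shift, or the C7 methylene may compete with C10 in the migration. Fallback, from 6 back to 13: the ring enlargement would be run as a Lewis acid-promoted epoxy alcohol semipinacol rearrangement, where migration of a tertiary alkyl group is well established. CH2=CHMgBr with CeCl3 in THF at −78 °C would add to 6 from the face opposite the angular methyl to give the vinyl carbinol F1. VO(acac)2 with t-BuOOH in CH2Cl2 would epoxidise it under direction of the tertiary hydroxyl to the epoxy alcohol F2. BF3·OEt2 at −78 °C would shift C10 to the oxirane carbon and give the ring-enlarged hydroxymethyl ketone F3. Dehydration with DCC and CuCl would give the methylene ketone F4. TiCl4-promoted conjugate propargylation of F4 with allenyltributylstannane, followed by equilibrating protonation at C9, would give 13.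

2. Step 11. Intramolecular oxypalladation of the alkyne by the C8 hydroxyl (a six-membered cyclisation–carbonylation) may compete with carbonylation at the alkyne terminus. Fallback, from 15 back to 16: the carboxyl carbon would be introduced by polar chemistry instead. Deprotonation of 15 with n-BuLi (4.3 equiv) in THF/DMPU at −78 to −20 °C and quenching with CO2 would, after acidification (which returns the O-carbonates to hydroxyls), give the alkynoic acid F5. TMSCHN2 in MeOH/toluene would esterify only the carboxylic acid and give 16.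

3. Step 13. Chemoselectivity may be lost, either by oxidation of the secondary C3 hydroxyl or by overoxidation at the C8–C17 glycol. Fallback, from 17 to 18: the glycol alone would be activated as a tin acetal. Bu2SnO in toluene at reflux with removal of water would form the five-membered dibutylstannylene acetal F6 only at the C8/C17 1,2-diol. Brominolysis with NBS in CHCl3 at 20 °C would oxidise the primary carbinol carbon within the stannylene to the α-hydroxy aldehyde 18, the isolated C3 hydroxyl not being activated.

Further compounds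
F1 | step 8 | (1S,3aR,5R,7aR)-1-ethenyl-4,4,7a-trimethyloctahydro-1H-indene-1,5-diol | O[C@@]1(C=C)[C@]2(C)CC[C@@H](O)C(C)(C)[C@H]2CC1
F2 | step 8 | (1R,3aR,5R,7aR)-4,4,7a-trimethyl-1-(oxiran-2-yl)octahydro-1H-indene-1,5-diol, oxirane carbon as formed in the directed epoxidation | O[C@@]1(C3CO3)[C@]2(C)CC[C@@H](O)C(C)(C)[C@H]2CC1
F3 | step 8 | (4aS,6R,8aR)-6-hydroxy-1-(hydroxymethyl)-5,5,8a-trimethyloctahydronaphthalen-2(1H)-one, C9 epimers | OCC1[C@]2(C)CC[C@@H](O)C(C)(C)[C@H]2CCC1=O
F4 | step 8 | (4aS,6R,8aR)-6-hydroxy-5,5,8a-trimethyl-1-methylideneoctahydronaphthalen-2(1H)-one | C=C1[C@]2(C)CC[C@@H](O)C(C)(C)[C@H]2CCC1=O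
F5 | step 11 | 5-[(1S,2R,4aS,6R,8aR)-2,6-dihydroxy-2-(hydroxymethyl)-5,5,8a-trimethyldecahydronaphthalen-1-yl]pent-2-ynoic acid | OC(=O)C#CCC[C@H]1[C@]2(C)CC[C@@H](O)C(C)(C)[C@H]2CC[C@]1(O)CO
F6 | step 13 | C8,C17-O-dibutylstannylene acetal of 17 (2,2-dibutyl-1,3,2-dioxastannolane spiro-fused at C8) | COC(=O)/C=C(/C)CC[C@H]1[C@]2(C)CC[C@@H](O)C(C)(C)[C@H]2CC[C@]13CO[Sn](CCCC)(CCCC)O3
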